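**Retrosynthetic overview**

1. The route rests on one feature of the bicyclic core: carbon C7a (tertiary OH and lactone C=O on the same carbon) together with the ring arc C7–C6–C5 is a masked furan-2-carboxylic acid, the OH oxygen being the former furan oxygen. The γ-lactone C1–O2–C3 is the tether that holds this furan to the enone alkene C3a=C4.
2. Target 27 ⇐ ketone 24 (Saegusa–Ito desaturation, C5=C6) ⇐ iodide 17 + bromopyranone 23 (nickel cross-electrophile coupling at the CH2–C3 bond of the pyranone).
3. 17 ⇐ β-hydroxy ketone 15 ⇐ oxa-bridged ketone 14 (SmI2 cleavage of the C5–O bond) ⇐ acetyl adduct 10 (hydrogenation, Baeyer–Villiger, methanolysis, oxidation).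
4. 10 ⇐ allyl furan-2-carboxylate 9 by intramolecular furan Diels–Alder addition (bonds C7a–C3a and C4–C5). 9 ⇐ 1, 2, 4 and 7, with the (E)-alkene set by a Horner–Wadsworth–Emmons step.
5. Ring order: the furan rings are bought; carbocycle and γ-lactone close together in step 6; the 2-pyranone is made separately (step 16) and attached last (step 17).

Key step: step 6

The enantiomer of the oxazaborolidinium catalyst is chosen to deliver the (3aR,7aR) series; the sense of induction has to be checked at alcohol 13.

**Route**

Step 1
Reactants: 1 triethyl phosphonoacetate; 2 benzyl 2-bromoethyl ether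
Product: 3 ethyl 4-(benzyloxy)-2-(diethoxyphosphoryl)butanoate (racemic)
Conditions: NaH, NaI (cat.), DMF, 0 → 60 °C
Reagents that add atoms: none
Why: SN2 C-alkylation of the sodium phosphonoacetate carbanion with the primary bromide should give the α-substituted phosphonate; its stereocenter is lost in step 2.

Step 2
Reactants: 3 ethyl 4-(benzyloxy)-2-(diethoxyphosphoryl)butanoate; 4 methylglyoxal (40% in water)
Product: 5 ethyl (E)-2-[2-(benzyloxy)ethyl]-4-oxopent-2-enoate
Conditions: K2CO3, THF–H2O, 0 → 23 °C; minor (Z)-isomer removed by chromatography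
Reagents that add atoms: none
Why: Horner–Wadsworth–Emmons olefination at the aldehyde carbon of methylglyoxal should give the trisubstituted alkene with the acetyl group anti to the ester (the usual E preference and the more stable arrangement of the two carbonyl groups), which fixes the alkene geometry that later places the acetyl group endo.

Step 3
Reactants: 5 ethyl (E)-2-[2-(benzyloxy)ethyl]-4-oxopent-2-enoate
Product: 6 (E)-2-[2-(benzyloxy)ethyl]pent-2-ene-1,4-diol (racemic at C4)
Conditions: i-Bu2AlH (4.5 equiv), CH2Cl2, −78 → 0 °C; aq. potassium sodium tartrate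
Reagents that add atoms: none
Why: 1,2-reduction of ester and ketone by the aluminium hydride should give the ene-diol with the alkene geometry and the benzyl ether untouched; the new carbinol centre is racemic and is removed in step 5.

Step 4
Reactants: 6 (E)-2-[2-(benzyloxy)ethyl]pent-2-ene-1,4-diol; 7 furan-2-carbonyl chloride
Product: 8 (E)-2-[2-(benzyloxy)ethyl]-4-hydroxypent-2-en-1-yl furan-2-carboxylate
Conditions: 7 (1.0 equiv), pyridine, CH2Cl2, −40 → 0 °C
Reagents that add atoms: none
Why: O-acylation with an acid chloride at low temperature should select the primary allylic hydroxyl over the secondary one, so the two oxygen functions are differentiated without a protecting-group step.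

Step 5
Reactants: 8 (E)-2-[2-(benzyloxy)ethyl]-4-hydroxypent-2-en-1-yl furan-2-carboxylate
Product: 9 (E)-2-[2-(benzyloxy)ethyl]-4-oxopent-2-en-1-yl furan-2-carboxylate
Conditions: Dess–Martin periodinane, CH2Cl2, 0 → 23 °C
Reagents that add atoms: none
Why: Dess–Martin oxidation of the secondary allylic alcohol should restore the methyl ketone under neutral conditions that leave the furoate and the (E)-alkene unchanged.

Step 6
Reactants: 9 (E)-2-[2-(benzyloxy)ethyl]-4-oxopent-2-en-1-yl furan-2-carboxylate
Product: 10 exo-tethered cycloadduct, 4-acetyl-3a-[2-(benzyloxy)ethyl]-3a,4,5,7a-tetrahydro-5,7a-epoxyisobenzofuran-1(3H)-one (lactone CH2 syn to the oxygen bridge, side chain endo, acetyl endo)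
Conditions: tetrahydro-1-(2-methylphenyl)-3,3-diphenyl-1H,3H-pyrrolo[1,2-c][1,3,2]oxazaborole (20 mol%, whichever enantiomer leads to the 3aR,7aR series), HNTf2 (18 mol%), CH2Cl2 (0.02 M), −40 °C; Et3N quench at −40 °C, crude product kept cold
Reagents that add atoms: none
Why: Proposed new method: the cationic boron Lewis acid should bind the more basic acetyl oxygen rather than the furoate, lower the enone LUMO and let the tethered furan add suprafacially as the 4π partner in a concerted but asynchronous [4+2] addition, the bond from furan C2 to the enone β-carbon (the two future fully substituted carbons) running ahead of the bond from furan C5 to the acetyl-bearing carbon; the closest known reactions are Lewis-acid-promoted intramolecular furan Diels–Alder additions through ether, amine, amide and all-carbon tethers and intermolecular oxazaborolidinium-catalysed additions of furans to enones and acrylates, whereas an allyl furan-2-carboxylate has not been shown to react in this way. The γ-lactone closes in a 5-exo sense through the three-atom C(=O)–O–CH2 tether (from the E rotamer of the ester), and the six-membered carbocycle, and with it the 7-oxabicyclo[2.2.1]heptene, closes by the cycloaddition itself. The short tether can only span the exo face, so the lactone CH2 ends syn to the oxygen bridge and the benzyloxyethyl chain endo, which fixes the relative configuration of both bridgeheads and the quaternary carbon, while the (E)-geometry of 9 places the acetyl group endo. The absolute configuration comes from the catalyst, which covers one face of the bound s-trans enone. The step needs chemoselective activation of the ketone, exo-tether closure and enantiofacial control, secured by the higher basicity of the ketone, the tether length and the single alkene geometry; cycloreversion is held back by the low temperature and by hydrogenating 10 at once.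

Step 7
Reactants: 10 exo-tethered cycloadduct
Product: 11 4-acetyl-3a-[2-(benzyloxy)ethyl]hexahydro-5,7a-epoxyisobenzofuran-1(3H)-one
Conditions: H2 (1 atm), 5% Rh/Al2O3, EtOAc, 0 °C, directly on crude 10
Reagents that add atoms: none
Why: heterogeneous hydrogenation of the strained oxanorbornene alkene is fast at 0 °C and removes the possibility of retro-Diels–Alder cleavage, while rhodium on alumina should spare the benzyl ether, ketone and lactone; no stereocenter is created.

Step 8
Reactants: 11 4-acetyl-3a-[2-(benzyloxy)ethyl]hexahydro-5,7a-epoxyisobenzofuran-1(3H)-one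
Product: 12 3a-[2-(benzyloxy)ethyl]-1-oxooctahydro-5,7a-epoxyisobenzofuran-4-yl acetate (endo acetate)
Conditions: mCPBA, CH2Cl2, 23 → 40 °C
Reagents that add atoms: mCPBA (3-chloroperoxybenzoic acid), OOC(=O)c1cccc(Cl)c1
Why: Baeyer–Villiger oxidation in which the secondary ring carbon should migrate in preference to methyl with retention of configuration, turning the acetyl group into the oxygen substituent needed on that carbon.

Step 9
Reactants: 12 endo acetate
Product: 13 3a-[2-(benzyloxy)ethyl]-4-hydroxyhexahydro-5,7a-epoxyisobenzofuran-1(3H)-one (endo alcohol)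
Conditions: K2CO3 (0.3 equiv), MeOH, 0 °C; AcOH quench, concentration
Reagents that add atoms: none
Why: base-catalysed transesterification should release the secondary alcohol, and any lactone that is opened by methanol should re-close on the mildly acidic work-up because the exo hydroxymethyl group and the bridgehead ester are held next to each other.

Step 10
Reactants: 13 endo alcohol
Product: 14 3a-[2-(benzyloxy)ethyl]hexahydro-5,7a-epoxyisobenzofuran-1,4-dione
Conditions: Dess–Martin periodinane, CH2Cl2, 23 °C
Reagents that add atoms: none
Why: Dess–Martin oxidation of the hindered secondary alcohol should give the ketone, whose two α-carbons are a bridgehead and a quaternary carbon, so neither epimerisation nor enolisation can interfere.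

Step 11
Reactants: 14 oxa-bridged keto lactone
Product: 15 (3aR,7aR)-3a-[2-(benzyloxy)ethyl]-7a-hydroxyhexahydro-2-benzofuran-1,4-dione
Conditions: SmI2 (2.2 equiv), THF–MeOH, −78 °C; sat. NH4Cl
Reagents that add atoms: none
Why: reductive cleavage of an α-alkoxy ketone by SmI2 (ketyl formation, scission of the bridgehead C–O bond, second electron transfer to the samarium enolate, protonation), a reaction known for 7-oxabicyclo[2.2.1]heptan-2-ones, should open the oxygen bridge and release the tertiary alcohol; at −78 °C without HMPA the α-oxygenated lactone should not react, and the two remaining stereocenters are not involved.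

Step 12
Reactants: 15 β-hydroxy ketone benzyl ether
Product: 16 (3aR,7aR)-7a-hydroxy-3a-(2-hydroxyethyl)hexahydro-2-benzofuran-1,4-dione
Conditions: H2 (1 atm), Pd/C, EtOAc, 23 °C
Reagents that add atoms: none
Why: hydrogenolysis of the benzyl ether under neutral conditions should leave ketone, lactone and tertiary alcohol alone and avoids acid or base that could move the lactone onto the new primary hydroxyl (16 may rest partly as its cyclic hemiketal).

Step 13
Reactants: 16 primary alcohol
Product: 17 (3aR,7aR)-7a-hydroxy-3a-(2-iodoethyl)hexahydro-2-benzofuran-1,4-dione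
Conditions: I2, PPh3, imidazole, CH2Cl2, 0 °C
Reagents that add atoms: iodine, II
Why: Appel-type iodination (SN2 displacement at the alkoxyphosphonium salt) should convert only the primary alcohol, the tertiary alcohol being too hindered.

Step 14
Reactants: 18 ethyl but-2-ynoate
Product: 19 ethyl (E)-2,3-dibromobut-2-enoate
Conditions: Br2, CH2Cl2, 0 °C, dark
Reagents that add atoms: bromine, BrBr
Why: electrophilic anti-addition of bromine to the ynoate should give the (E)-dibromide, in which the β-bromine is cis to the ester.

Step 15
Reactants: 19 ethyl (E)-2,3-dibromobut-2-enoate; 20 3-ethynylfuran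
Product: 21 ethyl (E)-2-bromo-5-(furan-3-yl)-3-methylpent-2-en-4-ynoate
Conditions: PdCl2(PPh3)2 (2 mol%), CuI (4 mol%), Et3N, THF, 23 °C
Reagents that add atoms: none
Why: Sonogashira coupling should take place at the β-C–Br bond, the more electrophilic site for oxidative addition in 2,3-dibromoalkenoates, with retention of alkene geometry, so the alkynyl group ends cis to the ester and the α-bromide is kept.

Step 16
Reactants: 21 ethyl (E)-2-bromo-5-(furan-3-yl)-3-methylpent-2-en-4-ynoate
Product: 23 3-bromo-6-(furan-3-yl)-4-methyl-2H-pyran-2-one, via enynoic acid 22 (not isolated)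
Conditions: LiOH, THF–H2O, 0 → 23 °C; aq. HCl; then ZnBr2 (10 mol%), THF, 23 °C
Reagents that add atoms: lithium hydroxide, [Li+].[OH-]
Why: saponification followed by ZnBr2-promoted 6-endo-dig addition of the carboxylic acid to the furyl-substituted alkyne (cycloisomerisation) should close the 2-pyranone with the C3 bromide in place, which avoids an electrophilic bromination in the presence of the furan.

Step 17
Reactants: 17 iodide; 23 3-bromo-6-(furan-3-yl)-4-methyl-2H-pyran-2-one
Product: 24 (3aR,7aR)-3a-{2-[6-(furan-3-yl)-4-methyl-2-oxo-2H-pyran-3-yl]ethyl}-7a-hydroxyhexahydro-2-benzofuran-1,4-dione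
Conditions: NiBr2(MeOCH2CH2OMe) (10 mol%), 4,4′-di-tert-butyl-2,2′-bipyridine (10 mol%), Zn dust, NaI (cat.), DMA, 60 °C
Reagents that add atoms: none
Why: nickel-catalysed reductive cross-electrophile coupling, in which zerovalent nickel inserts into the sp2 C–Br bond, the primary iodide enters as an alkyl radical and reductive elimination forms the C(sp3)–C(sp2) bond, should join the fragments without a preformed organometallic reagent and tolerate ketone, lactone, free tertiary alcohol and furan; the enone is introduced only afterwards so that the alkyl radical has no acceptor to cyclise onto.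

Step 18
Reactants: 24 coupled saturated ketone
Product: 27 (3aR,7aR)-3a-{2-[6-(furan-3-yl)-4-methyl-2-oxo-2H-pyran-3-yl]ethyl}-7a-hydroxy-3,3a,7,7a-tetrahydro-2-benzofuran-1,4-dione (target), via bis-silyl enol ether 25 (not isolated), via silyl ether enone 26 (not isolated)
Conditions: TMSOTf, Et3N, CH2Cl2, 0 °C; then Pd(OAc)2, MeCN, 23 °C; then 1 M HCl, THF, 0 °C
Reagents that add atoms: none
Why: Saegusa–Ito oxidation, in which soft enolisation can occur only toward the single α-CH2 group (the other α-carbon is quaternary), the tertiary alcohol is silylated in passing, Pd(OAc)2 converts the silyl enol ether into the enone by β-hydride elimination and dilute acid removes the silyl ether, should give the target without touching either stereocenter.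

**Compound list**

1 | triethyl phosphonoacetate | CCOC(=O)CP(=O)(OCC)OCC | starting material
2 | benzyl 2-bromoethyl ether | BrCCOCc1ccccc1 | starting material
3 | ethyl 4-(benzyloxy)-2-(diethoxyphosphoryl)butanoate (racemic) | CCOC(=O)C(CCOCc1ccccc1)P(=O)(OCC)OCC | intermediate
4 | methylglyoxal (2-oxopropanal, 40% in water) | CC(=O)C=O | starting material
5 | ethyl (E)-2-[2-(benzyloxy)ethyl]-4-oxopent-2-enoate (acetyl trans to the ester) | CC(=O)/C=C(\CCOCc1ccccc1)C(=O)OCC | intermediate
6 | (E)-2-[2-(benzyloxy)ethyl]pent-2-ene-1,4-diol (racemic at C4) | CC(O)/C=C(\CCOCc1ccccc1)CO | intermediate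
7 | furan-2-carbonyl chloride | O=C(Cl)c1ccco1 | starting material
8 | (E)-2-[2-(benzyloxy)ethyl]-4-hydroxypent-2-en-1-yl furan-2-carboxylate (racemic at C4) | CC(O)/C=C(\CCOCc1ccccc1)COC(=O)c1ccco1 | intermediate
9 | (E)-2-[2-(benzyloxy)ethyl]-4-oxopent-2-en-1-yl furan-2-carboxylate (acetyl trans to the furoyloxymethyl group) | CC(=O)/C=C(\CCOCc1ccccc1)COC(=O)c1ccco1 | intermediate
10 | 4-acetyl-3a-[2-(benzyloxy)ethyl]-3a,4,5,7a-tetrahydro-5,7a-epoxyisobenzofuran-1(3H)-one; 7-oxabicyclo[2.2.1]hept-5-ene with the lactone carbonyl on the bridgehead, lactone CH2 exo, side chain endo, acetyl endo; enantiomer as in the SMILES | O=C1OC[C@@]2(CCOCc3ccccc3)[C@H](C(C)=O)[C@@H]3C=C[C@]12O3 | intermediate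
11 | 4-acetyl-3a-[2-(benzyloxy)ethyl]hexahydro-5,7a-epoxyisobenzofuran-1(3H)-one (same configuration as 10) | O=C1OC[C@@]2(CCOCc3ccccc3)[C@H](C(C)=O)[C@@H]3CC[C@]12O3 | intermediate
12 | 3a-[2-(benzyloxy)ethyl]-1-oxooctahydro-5,7a-epoxyisobenzofuran-4-yl acetate (acetate endo) | O=C1OC[C@@]2(CCOCc3ccccc3)[C@H](OC(C)=O)[C@@H]3CC[C@]12O3 | intermediate
13 | 3a-[2-(benzyloxy)ethyl]-4-hydroxyhexahydro-5,7a-epoxyisobenzofuran-1(3H)-one (hydroxyl endo) | O=C1OC[C@@]2(CCOCc3ccccc3)[C@H](O)[C@@H]3CC[C@]12O3 | intermediate
14 | 3a-[2-(benzyloxy)ethyl]hexahydro-5,7a-epoxyisobenzofuran-1,4-dione (lactone CH2 syn to the oxygen bridge) | O=C1OC[C@@]2(CCOCc3ccccc3)C(=O)[C@@H]3CC[C@]12O3 | intermediate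
15 | (3aR,7aR)-3a-[2-(benzyloxy)ethyl]-7a-hydroxyhexahydro-2-benzofuran-1,4-dione (trans-fused lactone, OH cis to the lactone CH2) | C(OCC[C@@]12COC(=O)[C@@]1(O)CCCC2=O)c1ccccc1 | intermediate
16 | (3aR,7aR)-7a-hydroxy-3a-(2-hydroxyethyl)hexahydro-2-benzofuran-1,4-dione | OCC[C@@]12COC(=O)[C@@]1(O)CCCC2=O | intermediate
17 | (3aR,7aR)-7a-hydroxy-3a-(2-iodoethyl)hexahydro-2-benzofuran-1,4-dione | ICC[C@@]12COC(=O)[C@@]1(O)CCCC2=O | intermediate
18 | ethyl but-2-ynoate | CC#CC(=O)OCC | starting material
19 | ethyl (E)-2,3-dibromobut-2-enoate | C/C(Br)=C(Br)/C(=O)OCC | intermediate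
20 | 3-ethynylfuran | C#Cc1ccoc1 | starting material
21 | ethyl (E)-2-bromo-5-(furan-3-yl)-3-methylpent-2-en-4-ynoate (alkynyl cis to the ester) | C/C(C#Cc1ccoc1)=C(Br)/C(=O)OCC | intermediate
22 | (E)-2-bromo-5-(furan-3-yl)-3-methylpent-2-en-4-ynoic acid | C/C(C#Cc1ccoc1)=C(Br)/C(=O)O | intermediate (not isolated)
23 | 3-bromo-6-(furan-3-yl)-4-methyl-2H-pyran-2-one | Cc1cc(-c2ccoc2)oc(=O)c1Br | intermediate
24 | (3aR,7aR)-3a-{2-[6-(furan-3-yl)-4-methyl-2-oxo-2H-pyran-3-yl]ethyl}-7a-hydroxyhexahydro-2-benzofuran-1,4-dione | Cc1cc(-c2ccoc2)oc(=O)c1CC[C@@]12COC(=O)[C@@]1(O)CCCC2=O | intermediate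
25 | bis(trimethylsilyl) derivative of 24: C4 silyl enol ether (C4=C5) and 7a-silyl ether, configuration as in 24 | Cc1cc(-c2ccoc2)oc(=O)c1CC[C@@]12COC(=O)[C@@]1(O[Si](C)(C)C)CCC=C2O[Si](C)(C)C | intermediate (not isolated)
26 | 7a-O-trimethylsilyl ether of the target | Cc1cc(-c2ccoc2)oc(=O)c1CC[C@@]12COC(=O)[C@@]1(O[Si](C)(C)C)CC=CC2=O | intermediate (not isolated)
27 | (3aR,7aR)-3a-{2-[6-(furan-3-yl)-4-methyl-2-oxo-2H-pyran-3-yl]ethyl}-7a-hydroxy-3,3a,7,7a-tetrahydro-2-benzofuran-1,4-dione (CNP0550188.1) | Cc1cc(-c2ccoc2)oc(=O)c1CC[C@@]12COC(=O)[C@@]1(O)CC=CC2=O | target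

**Count and risks**

Total steps: 18. Longest linear sequence: 15 steps (steps 1–13, 17 and 18).

Steps most likely to fail:

Step 6 (proposed new method). The cycloaddition may stall because the ester tether rests in its unreactive rotamer and the acyl-substituted furan is a weak diene, or the catalyst may fail to tell the enone faces apart. The fallback sets out from 5 and comes back at 13, using only established reactions. Saponification of 5 (LiOH, THF–H2O) gives (E)-2-[2-(benzyloxy)ethyl]-4-oxopent-2-enoic acid F1, which is esterified with furan-2-ylmethanol (DCC, 4-(dimethylamino)pyridine) to the furfuryl ester F2. This is a furfuryl fumarate-type ester, a class for which the thermal intramolecular furan Diels–Alder addition is established; heating (toluene, 80 °C) should give the exo-tethered reverse-lactone adduct F3, whose enantiomers are separated on a chiral stationary phase. Hydrogenation (H2, Rh/Al2O3) gives the saturated adduct F4, Baeyer–Villiger oxidation (mCPBA) the endo acetate F5, and LiAlH4 reduces lactone and acetate to the triol F6. Oxidation with TEMPO (2,2,6,6-tetramethylpiperidine-1-oxyl, cat.) and PhI(OAc)2 should then attack the less shielded hydroxymethyl group on the oxygen-bearing bridgehead and close the lactone in the required orientation, while the secondary alcohol is left, which gives 13. If the isomeric lactone forms, it is reduced back to F6.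

Step 17. Hydrodehalogenation or homocoupling of either halide may outrun the cross-coupling, and the zinc salts may start retro-aldol equilibration of the β-hydroxy ketone. The fallback sets out from 17 and comes back at 24. Zinc insertion (Zn dust, LiCl, THF, 25 °C) gives the alkylzinc iodide F7, which is used at once in a Negishi coupling with 23 (Pd2(dba)3, 2-dicyclohexylphosphino-2′,6′-dimethoxybiphenyl, THF, 40 °C), a two-electron pathway without free alkyl radicals.

Step 18. Enolisation may be incomplete, or the palladium salt may attack the furan ring by C–H palladation and erode the last oxidation. The fallback sets out from 24 and comes back at 27. The silyl enol ether 25, made as in step 18, is treated with PhSeCl (CH2Cl2, −78 °C) and desilylated on work-up to the α-(phenylselanyl) ketone F8. Oxidation (NaIO4, THF–H2O, 0 °C) and syn-elimination of the selenoxide should give 27 without any transition metal.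

Further compounds
F1 | step 6 | (E)-2-[2-(benzyloxy)ethyl]-4-oxopent-2-enoic acid | CC(=O)/C=C(\CCOCc1ccccc1)C(=O)O
F2 | step 6 | furan-2-ylmethyl (E)-2-[2-(benzyloxy)ethyl]-4-oxopent-2-enoate | CC(=O)/C=C(\CCOCc1ccccc1)C(=O)OCc1ccco1
F3 | step 6 | reverse-lactone cycloadduct: 7-oxabicyclo[2.2.1]hept-5-ene with the lactone CH2 on the bridgehead, lactone carbonyl exo on the quaternary carbon, side chain endo, acetyl endo | C1OC(=O)[C@@]2(CCOCc3ccccc3)[C@H](C(C)=O)[C@@H]3C=C[C@]12O3
F4 | step 6 | saturated reverse-lactone adduct | C1OC(=O)[C@@]2(CCOCc3ccccc3)[C@H](C(C)=O)[C@@H]3CC[C@]12O3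
F5 | step 6 | endo acetate of the reverse-lactone series | C1OC(=O)[C@@]2(CCOCc3ccccc3)[C@H](OC(C)=O)[C@@H]3CC[C@]12O3
F6 | step 6 | triol: 7-oxabicyclo[2.2.1]heptane with hydroxymethyl on the bridgehead, exo hydroxymethyl and endo 2-(benzyloxy)ethyl on the quaternary carbon, endo hydroxyl on the next carbon | OC[C@@]2(CCOCc3ccccc3)[C@H](O)[C@@H]3CC[C@@]2(CO)O3
F7 | step 17 | {2-[(3aR,7aR)-7a-hydroxy-1,4-dioxohexahydro-2-benzofuran-3a-yl]ethyl}zinc iodide | I[Zn]CC[C@@]12COC(=O)[C@@]1(O)CCCC2=O
F8 | step 18 | 5-(phenylselanyl) derivative of 24 (selenium on the α-CH carbon, configuration there not defined) | Cc1cc(-c2ccoc2)oc(=O)c1CC[C@@]12COC(=O)[C@@]1(O)CCC([Se]c3ccccc3)C2=O
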